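**Retrosynthetic overview**
1. 15 ⇐ 13: the 3-O-PMB ether and the two MOM ethers are removed last.
2. 13 ⇐ 12: ring C (the pyranone, the only ring the route has to form) is opened at O1–C8a; forward, the C2 alkoxide displaces the fluorine ortho to the ketone (SNAr, retention at C2).
3. 12 ⇐ 7 + 9 + 10: the route rests on C3 of ring C, an oxygen-bearing carbon set between the C4 ketone and the C2 aryl carbinol. C3 is the carbene carbon of diazoketone 7 and gains its oxygen from alcohol 10 (C3–O) and C2 from aldehyde 9 (C2–C3) in one step.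
4. 7 ⇐ 1 (ring A bought; diiodination, MOM ether, double Stille prenylation with 4, detrifluoroacetylative diazo transfer); 9 ⇐ 8 (ring B bought).

Key step: step 7

Assumption: the enantiomer of the 3,3'-diiodo-BINOL zirconium catalyst used is the one that sends the ylide to the Si face of aldehyde 9 (R carbinol); both ligand antipodes are available, so the antipode is fixed by the sense of induction found.

**Route**

Step 1
Reactants: 1 2'-fluoro-4'-hydroxyacetophenone
Product: 2 1-(2-fluoro-4-hydroxy-3,5-diiodophenyl)ethan-1-one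
Conditions: NIS (2.1 equiv), TsOH·H2O (10 mol %), MeCN, rt
Reagents that add atoms: N-iodosuccinimide, O=C1CCC(=O)N1I
Why: Electrophilic aromatic iodination, in which the free phenol directs to its two ortho positions (C3 and C5) because the para position carries the acetyl group.

Step 2
Reactants: 2 1-(2-fluoro-4-hydroxy-3,5-diiodophenyl)ethan-1-one
Product: 3 1-[2-fluoro-3,5-diiodo-4-(methoxymethoxy)phenyl]ethan-1-one
Conditions: MOMCl, iPr2NEt, CH2Cl2, 0 °C → rt
Reagents that add atoms: chloromethyl methyl ether, COCCl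
Why: O-Alkylation of the acidic diiodophenol (Williamson-type acetal formation) gives a MOM ether that should survive the Pd, base, Rh and DDQ steps and leave with acid at the end.

Step 3
Reactants: 3 1-[2-fluoro-3,5-diiodo-4-(methoxymethoxy)phenyl]ethan-1-one; 4 tributyl(3-methylbut-2-en-1-yl)stannane
Product: 5 1-[2-fluoro-4-(methoxymethoxy)-3,5-bis(3-methylbut-2-en-1-yl)phenyl]ethan-1-one
Conditions: Pd(PPh3)4 (10 mol %), 4 (2.5 equiv), DMF, 90 °C
Reagents that add atoms: none
Why: Double Stille cross-coupling, in which reductive elimination at the less substituted allyl terminus should give the linear prenyl groups while the aryl fluoride, ketone and MOM ether are inert to Pd(0) under neutral conditions.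

Step 4
Reactants: 5 1-[2-fluoro-4-(methoxymethoxy)-3,5-bis(3-methylbut-2-en-1-yl)phenyl]ethan-1-one
Product: 6 4,4,4-trifluoro-1-[2-fluoro-4-(methoxymethoxy)-3,5-bis(3-methylbut-2-en-1-yl)phenyl]butane-1,3-dione (used crude)
Conditions: LiHMDS (1.1 equiv), THF, −78 °C; CF3CO2CH2CF3 (1.2 equiv); then aq. HCl
Reagents that add atoms: 2,2,2-trifluoroethyl trifluoroacetate, O=C(OCC(F)(F)F)C(F)(F)F
Why: Claisen-type trifluoroacetylation of the kinetic lithium enolate activates the methyl ketone for diazo transfer (first half of the Danheiser detrifluoroacetylative procedure).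

Step 5
Reactants: 6 4,4,4-trifluoro-1-[2-fluoro-4-(methoxymethoxy)-3,5-bis(3-methylbut-2-en-1-yl)phenyl]butane-1,3-dione
Product: 7 2-diazo-1-[2-fluoro-4-(methoxymethoxy)-3,5-bis(3-methylbut-2-en-1-yl)phenyl]ethan-1-one
Conditions: MsN3 (1.5 equiv), Et3N (1.5 equiv), H2O (1 equiv), MeCN, rt
Reagents that add atoms: methanesulfonyl azide, CS(=O)(=O)N=[N+]=[N-]
Why: Regitz diazo transfer to the 1,3-diketone with loss of the trifluoroacetyl group onto the sulfonamide nitrogen (detrifluoroacetylative diazo transfer) should give the terminal diazoketone under conditions that leave the aryl fluoride and the prenyl groups alone.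

Step 6
Reactants: 8 4-hydroxybenzaldehyde
Product: 9 4-(methoxymethoxy)benzaldehyde
Conditions: MOMCl, iPr2NEt, CH2Cl2, 0 °C → rt
Reagents that add atoms: chloromethyl methyl ether, COCCl
Why: O-Alkylation of the phenol (MOM ether formation) masks the B-ring hydroxyl with the same acid-labile group as on ring A.

Step 7
Reactants: 7 2-diazo-1-[2-fluoro-4-(methoxymethoxy)-3,5-bis(3-methylbut-2-en-1-yl)phenyl]ethan-1-one; 9 4-(methoxymethoxy)benzaldehyde; 10 4-methoxybenzyl alcohol
Product: 12 (2R,3R)-1-[2-fluoro-4-(methoxymethoxy)-3,5-bis(3-methylbut-2-en-1-yl)phenyl]-3-hydroxy-2-[(4-methoxyphenyl)methoxy]-3-[4-(methoxymethoxy)phenyl]propan-1-one (anti adduct), via protic oxonium ylide 11 (not isolated)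
Conditions: Rh2(OAc)4 (2 mol %), Zr(OnBu)4/3,3'-I2-BINOL (15 mol %; ligand antipode chosen for the (2R,3R) adduct), 4 Å MS, CH2Cl2, 0 °C; 7 and 10 (1.2 equiv) added over 2 h to 9 (1.5 equiv)
Reagents that add atoms: none
Why: Proposed new method: Rh2(OAc)4 turns diazoketone 7 into an acceptor carbene, alcohol 10 adds to it to give the protic oxonium ylide 11 (an enol equivalent), and 11 adds to aldehyde 9 held on the chiral Zr(IV) BINOLate before the 1,2-proton shift can deliver the plain O–H insertion product, so that C3–O and C2–C3 form in one operation and no ring is closed. The closest known reaction type is the Rh(II)/chiral Zr–BINOL (or chiral phosphoric acid) co-catalysed three-component coupling of aryldiazoacetates, benzylic alcohols and aldehydes; the extension lies in the terminal, acceptor-only aryl diazoketone, whose ylide is less stabilised but also less hindered. C2 (the carbinol carbon) is set by the 3,3'-diiodo-BINOLate, which shields one face of the Zr-bound aldehyde so that the ylide adds to the Si face and gives the R configuration. C3 follows from an open, antiperiplanar transition state of the kind that operates in Zr–BINOL Mukaiyama aldol additions, which should favour the anti (2R,3R) adduct. The step needs ylide formation to beat cyclopropanation, C–H insertion and intramolecular trapping, which the substrate secures: the carbene carbon has no β-hydrogen, the ortho substituent is fluorine and cannot form a cyclic ylide as an ortho alkoxy group would, and slow addition into excess 9 and 10 keeps the prenyl alkenes from competing. It also needs aldol trapping to outrun the proton shift, which the Lewis-acid activation of the electron-rich aldehyde 9 is there to provide.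

Step 8
Reactants: 12 (2R,3R)-1-[2-fluoro-4-(methoxymethoxy)-3,5-bis(3-methylbut-2-en-1-yl)phenyl]-3-hydroxy-2-[(4-methoxyphenyl)methoxy]-3-[4-(methoxymethoxy)phenyl]propan-1-one
Product: 13 (2R,3R)-3-[(4-methoxyphenyl)methoxy]-7-(methoxymethoxy)-2-[4-(methoxymethoxy)phenyl]-6,8-bis(3-methylbut-2-en-1-yl)-2,3-dihydro-4H-chromen-4-one
Conditions: Cs2CO3 (1.5 equiv), DMF, 0 °C → rt
Reagents that add atoms: none
Why: Intramolecular SNAr (6-exo closure through a Meisenheimer complex stabilised by the ortho ketone) in which the C2 alkoxide displaces fluoride without breaking the C2–O bond, so C2 keeps its configuration and the trans (2R,3R) arrangement is also the preferred one at the base-labile C3.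

Step 9
Reactants: 13 (2R,3R)-3-[(4-methoxyphenyl)methoxy]-7-(methoxymethoxy)-2-[4-(methoxymethoxy)phenyl]-6,8-bis(3-methylbut-2-en-1-yl)-2,3-dihydro-4H-chromen-4-one
Product: 14 (2R,3R)-3-hydroxy-7-(methoxymethoxy)-2-[4-(methoxymethoxy)phenyl]-6,8-bis(3-methylbut-2-en-1-yl)-2,3-dihydro-4H-chromen-4-one
Conditions: DDQ (1.3 equiv), CH2Cl2/pH 7 buffer (10:1), 0 °C
Reagents that add atoms: none
Why: Oxidative PMB ether cleavage (hydride abstraction by DDQ, hydrolysis of the oxocarbenium ion) should be much faster than attack on the prenyl groups of the non-phenolic ring A and touches neither the MOM ethers nor a stereocentre.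

Step 10
Reactants: 14 (2R,3R)-3-hydroxy-7-(methoxymethoxy)-2-[4-(methoxymethoxy)phenyl]-6,8-bis(3-methylbut-2-en-1-yl)-2,3-dihydro-4H-chromen-4-one
Product: 15 Lespeflorin B2, (2R,3R)-3,7-dihydroxy-2-(4-hydroxyphenyl)-6,8-bis(3-methylbut-2-en-1-yl)-2,3-dihydro-4H-chromen-4-one
Conditions: 3 M aq. HCl, MeOH, 40 °C
Reagents that add atoms: none
Why: Acid-catalysed acetal exchange of both MOM ethers with methanol, run dilute and warm rather than hot so that the freed 7-OH does not add to the flanking prenyl alkenes and the trans-dihydroflavonol centres stay untouched.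

**Compound list**
1 | 2'-fluoro-4'-hydroxyacetophenone | CC(=O)c1ccc(O)cc1F | starting material
2 | 1-(2-fluoro-4-hydroxy-3,5-diiodophenyl)ethan-1-one | CC(=O)c1cc(I)c(O)c(I)c1F | intermediate
3 | 1-[2-fluoro-3,5-diiodo-4-(methoxymethoxy)phenyl]ethan-1-one | CC(=O)c1cc(I)c(OCOC)c(I)c1F | intermediate
4 | tributyl(3-methylbut-2-en-1-yl)stannane | CC(C)=CC[Sn](CCCC)(CCCC)CCCC | starting material
5 | 1-[2-fluoro-4-(methoxymethoxy)-3,5-bis(3-methylbut-2-en-1-yl)phenyl]ethan-1-one | CC(=O)c1cc(CC=C(C)C)c(OCOC)c(CC=C(C)C)c1F | intermediate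
6 | 4,4,4-trifluoro-1-[2-fluoro-4-(methoxymethoxy)-3,5-bis(3-methylbut-2-en-1-yl)phenyl]butane-1,3-dione | O=C(CC(=O)C(F)(F)F)c1cc(CC=C(C)C)c(OCOC)c(CC=C(C)C)c1F | intermediate
7 | 2-diazo-1-[2-fluoro-4-(methoxymethoxy)-3,5-bis(3-methylbut-2-en-1-yl)phenyl]ethan-1-one | [N-]=[N+]=CC(=O)c1cc(CC=C(C)C)c(OCOC)c(CC=C(C)C)c1F | intermediate
8 | 4-hydroxybenzaldehyde | O=Cc1ccc(O)cc1 | starting material
9 | 4-(methoxymethoxy)benzaldehyde | COCOc1ccc(C=O)cc1 | intermediate
10 | 4-methoxybenzyl alcohol | COc1ccc(CO)cc1 | starting material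
11 | protic oxonium ylide from the carbene of 7 and alcohol 10 (Z enolate form, not isolated) | COc1ccc(C[OH+]/C=C(\[O-])c2cc(CC=C(C)C)c(OCOC)c(CC=C(C)C)c2F)cc1 | intermediate
12 | (2R,3R)-1-[2-fluoro-4-(methoxymethoxy)-3,5-bis(3-methylbut-2-en-1-yl)phenyl]-3-hydroxy-2-[(4-methoxyphenyl)methoxy]-3-[4-(methoxymethoxy)phenyl]propan-1-one | O[C@H](c1ccc(OCOC)cc1)[C@@H](OCc1ccc(OC)cc1)C(=O)c1cc(CC=C(C)C)c(OCOC)c(CC=C(C)C)c1F | intermediate
13 | (2R,3R)-3-[(4-methoxyphenyl)methoxy]-7-(methoxymethoxy)-2-[4-(methoxymethoxy)phenyl]-6,8-bis(3-methylbut-2-en-1-yl)-2,3-dihydro-4H-chromen-4-one | CC(C)=CCc1cc2c(c(CC=C(C)C)c1OCOC)O[C@H](c1ccc(OCOC)cc1)[C@@H](OCc1ccc(OC)cc1)C2=O | intermediate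
14 | (2R,3R)-3-hydroxy-7-(methoxymethoxy)-2-[4-(methoxymethoxy)phenyl]-6,8-bis(3-methylbut-2-en-1-yl)-2,3-dihydro-4H-chromen-4-one | CC(C)=CCc1cc2c(c(CC=C(C)C)c1OCOC)O[C@H](c1ccc(OCOC)cc1)[C@@H](O)C2=O | intermediate
15 | Lespeflorin B2 | CC(C)=CCc1cc2c(c(CC=C(C)C)c1O)O[C@H](c1ccc(O)cc1)[C@@H](O)C2=O | target

**Step count**
Total steps: 10. Longest linear sequence: 9 steps (steps 1–5 and 7–10).

**Steps most likely to fail**

1. Step 7 (Proposed new method). The ylide may undergo the 1,2-proton shift before it meets the electron-rich aldehyde (plain O–H insertion), or it may add with poor facial or anti/syn control. A syn adduct of the right C2 configuration should still converge, because after ring closure C3 can equilibrate under base towards the trans isomer; a wrong C2 configuration cannot be corrected.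
Fallback (known chemistry; both stereocentres and ring C are made another way). It sets out from stannane 4 and aldehyde 9 and returns at the target 15. Commercial 2',4'-dihydroxyacetophenone F1 is diiodinated (NIS, MeCN) to 1-(2,4-dihydroxy-3,5-diiodophenyl)ethan-1-one F2 and protected (NaH, MOMCl, DMF) as the bis-MOM ether F3. Double Stille coupling with 4 (Pd(PPh3)4, DMF) gives the diprenyl ketone F4. Claisen–Schmidt condensation with 9 (KOH, EtOH) gives the (E)-chalcone F5. Juliá–Colonna epoxidation (poly-L-leucine, the antipode that gives (2R,3S) oxides from simple chalcones; urea–H2O2, DBU, THF) is nucleophilic and should spare the prenyl alkenes, giving the (2R,3S)-epoxy ketone F6. HCl in MeOH then removes the three MOM groups, and the freed 2'-OH opens the epoxide at the benzylic carbon with inversion (6-endo) to give 15 directly.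

2. Step 8. Retro-aldol cleavage of the alkoxide, base-induced dehydration, or ring-opening of the product enolate may compete with or follow the fluoride displacement on the alkyl-substituted ring and erode the C2 configuration.
Fallback (the ring is closed on an arene activated by the two iodine atoms, and prenylation is moved behind the ring closure). It sets out from diiodide 3 and returns at 13. 3 is taken through the chemistry of steps 4, 5 and 7 without prenylation: trifluoroacetylation to the diiodo trifluoromethyl diketone F7, diazo transfer to the diiodo diazoketone F8, and three-component coupling with 9 and 10 through the diiodo oxonium ylide F9 to the diiodo anti adduct F10. In F10 the fluorine has iodine ortho and para to it, so the SNAr closure (Cs2CO3, DMF, −20 → 0 °C) should run at a temperature where retro-aldol is slow and give the diiodo chromanone F11. Double Stille coupling of F11 with 4 under the neutral conditions of step 3 gives 13.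

3. Step 3. Transmetalation of the prenyl stannane at its γ-carbon (reverse-prenyl products), slow coupling at the doubly ortho-substituted C3 iodide and protodeiodination may lower the amount of clean diprenyl product.
Fallback (prenyl groups built in two stages). It sets out from 3 and returns at 5. Stille coupling with allyltributylstannane, which has no α/γ ambiguity, gives the diallyl ketone F12. Olefin cross-metathesis with 2-methyl-2-butene (Grubbs second-generation catalyst, CH2Cl2, 40 °C) then converts both allyl groups into prenyl groups.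

**Further compounds**
F1 | step 7 | 2',4'-dihydroxyacetophenone (purchased starting material of the fallback) | CC(=O)c1ccc(O)cc1O
F2 | step 7 | 1-(2,4-dihydroxy-3,5-diiodophenyl)ethan-1-one | CC(=O)c1cc(I)c(O)c(I)c1O
F3 | step 7 | 1-[3,5-diiodo-2,4-bis(methoxymethoxy)phenyl]ethan-1-one | CC(=O)c1cc(I)c(OCOC)c(I)c1OCOC
F4 | step 7 | 1-[2,4-bis(methoxymethoxy)-3,5-bis(3-methylbut-2-en-1-yl)phenyl]ethan-1-one | CC(=O)c1cc(CC=C(C)C)c(OCOC)c(CC=C(C)C)c1OCOC
F5 | step 7 | (E)-1-[2,4-bis(methoxymethoxy)-3,5-bis(3-methylbut-2-en-1-yl)phenyl]-3-[4-(methoxymethoxy)phenyl]prop-2-en-1-one | COCOc1ccc(/C=C/C(=O)c2cc(CC=C(C)C)c(OCOC)c(CC=C(C)C)c2OCOC)cc1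
F6 | step 7 | [2,4-bis(methoxymethoxy)-3,5-bis(3-methylbut-2-en-1-yl)phenyl][(2R,3S)-3-[4-(methoxymethoxy)phenyl]oxiran-2-yl]methanone | O=C(c1cc(CC=C(C)C)c(OCOC)c(CC=C(C)C)c1OCOC)[C@@H]1O[C@H]1c1ccc(OCOC)cc1
F7 | step 8 | 4,4,4-trifluoro-1-[2-fluoro-3,5-diiodo-4-(methoxymethoxy)phenyl]butane-1,3-dione | O=C(CC(=O)C(F)(F)F)c1cc(I)c(OCOC)c(I)c1F
F8 | step 8 | 2-diazo-1-[2-fluoro-3,5-diiodo-4-(methoxymethoxy)phenyl]ethan-1-one | [N-]=[N+]=CC(=O)c1cc(I)c(OCOC)c(I)c1F
F9 | step 8 | protic oxonium ylide from the carbene of F8 and alcohol 10 (not isolated) | COc1ccc(C[OH+]/C=C(\[O-])c2cc(I)c(OCOC)c(I)c2F)cc1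
F10 | step 8 | (2R,3R)-1-[2-fluoro-3,5-diiodo-4-(methoxymethoxy)phenyl]-3-hydroxy-2-[(4-methoxyphenyl)methoxy]-3-[4-(methoxymethoxy)phenyl]propan-1-one | O[C@H](c1ccc(OCOC)cc1)[C@@H](OCc1ccc(OC)cc1)C(=O)c1cc(I)c(OCOC)c(I)c1F
F11 | step 8 | (2R,3R)-6,8-diiodo-3-[(4-methoxyphenyl)methoxy]-7-(methoxymethoxy)-2-[4-(methoxymethoxy)phenyl]-2,3-dihydro-4H-chromen-4-one | COCOc1c(I)cc2c(c1I)O[C@H](c1ccc(OCOC)cc1)[C@@H](OCc1ccc(OC)cc1)C2=O
F12 | step 3 | 1-[2-fluoro-4-(methoxymethoxy)-3,5-di(prop-2-en-1-yl)phenyl]ethan-1-one | CC(=O)c1cc(CC=C)c(OCOC)c(CC=C)c1F
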